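**Strategy.** The dihydropyran ring (O1, C2 methyl, C3 formyl, C4 acetate arm, C5 ester, C6) is traced back to a cyclohexene that already holds C2, C3, C4, C5 and the C3 formyl group, while its ring alkene holds C6 and the future ester carbon. One catalytic asymmetric endo Diels–Alder reaction of an (E)-configured 2-silyloxy-1,3-pentadiene with an (E)-enal bearing the arm as a silylated hydroxyethyl chain forms C2–C3 and C4–C5, closes that carbocycle and sets all three stereocentres. Ozonolysis of the silyl enol ether, Baeyer–Villiger insertion of O1 with retention and formyl transfer to C5 then recut the carbocycle into the heterocycle; hydroxytyrosol is attached last.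

Key step: step 4

Remark on numbering: O1 and C2–C6 are the pyran atoms of the target, and C7 is the carbon of the C5 methyl ester.

Assumption: the formyl C–H···O binding model for protonated oxazaborolidines predicts attack on the Cα Re face of the enal with the (S)-catalyst. The equally available (R)-catalyst would be used if the adduct proved antipodal.

**Step 1**
Reactants: 1 (E)-pent-3-en-2-one
Product: 2 (E)-2-(triisopropylsilyloxy)penta-1,3-diene
Conditions: LiN(iPr)2 (LDA, 1.05 equiv), THF, −78 °C; TIPSOTf, −78 → 0 °C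
Reagents that add atoms: triisopropylsilyl trifluoromethanesulfonate, CC(C)[Si](OS(=O)(=O)C(F)(F)F)(C(C)C)C(C)C
Why: Kinetic enolate formation and O-silylation: at −78 °C the hindered amide removes an α′-methyl proton faster than a γ-proton, and the hard silyl triflate traps the cross-conjugated enolate on oxygen without touching the (E)-alkene.

**Step 2**
Reactants: 3 but-3-en-1-ol
Product: 4 (but-3-en-1-yloxy)(tert-butyl)dimethylsilane
Conditions: TBSCl, imidazole, CH2Cl2, 0 °C → rt
Reagents that add atoms: tert-butyldimethylsilyl chloride, CC(C)(C)[Si](C)(C)Cl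
Why: Standard imidazole-promoted silyl ether formation of an unhindered primary alcohol.

**Step 3**
Reactants: 4 (but-3-en-1-yloxy)(tert-butyl)dimethylsilane; 5 (E)-but-2-enal (crotonaldehyde, 4 equiv)
Product: 6 (E)-5-(tert-butyldimethylsilyloxy)pent-2-enal
Conditions: second-generation Hoveyda–Grubbs catalyst RuCl2(H2IMes)(=CH-C6H4-2-OiPr) (2 mol %), CH2Cl2, 40 °C
Reagents that add atoms: none
Why: Olefin cross-metathesis of a fast-reacting terminal alkene with an excess of an electron-poor enal favours the cross product and, being reversible, should settle on the (E)-enal while propene escapes.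

**Step 4**
Reactants: 2 (E)-2-(triisopropylsilyloxy)penta-1,3-diene (1.5 equiv); 6 (E)-5-(tert-butyldimethylsilyloxy)pent-2-enal
Product: 7 (1S,2R,6R)-6-[2-(tert-butyldimethylsilyloxy)ethyl]-2-methyl-4-(triisopropylsilyloxy)cyclohex-3-ene-1-carbaldehyde (methyl cis to formyl; formyl trans to the side chain)
Conditions: (S)-3,3-diphenyl-1-(2-methylphenyl)tetrahydro-1H,3H-pyrrolo[1,2-c][1,3,2]oxazaborole (20 mol %), HN(SO2CF3)2 (18 mol %), CH2Cl2, −78 → −40 °C; Et3N quench
Reagents that add atoms: none
Why: Protonation of the oxazaborolidine gives a cationic boron Lewis acid that binds the formyl oxygen of 6 (supported by a formyl C–H···O contact), lowers the enal LUMO and triggers a concerted, asynchronous [4π+2π] cycloaddition; the closest known reaction type is the oxazaborolidinium-catalysed Diels–Alder reaction of 2-silyloxy dienes with α,β-unsaturated aldehydes. The one new ring, the cyclohexene, closes by intermolecular suprafacial–suprafacial union of both diene termini with Cα and Cβ of the enal, with C4–C5 formation running ahead of C2–C3. Regiochemistry is secured by the substrate, because the 2-silyloxy and 4-methyl groups both raise the HOMO coefficient at the CH2 terminus, which therefore bonds to the electrophilic β-carbon. The C3/C4 trans relation follows from the (E)-geometry of 6, the C2/C3 cis relation from the (E)-geometry of 2 combined with the endo orientation of the coordinated formyl group, and the absolute sense from the catalyst, whose phenyl group covers one face of the s-trans enal so that 2 adds to the Cα Re face. The step needs [4+2] addition to win over Mukaiyama aldol attack at the formyl carbon and over protodesilylation of 2; the bulky TIPS group, the low temperature and the weakly basic TBS ether are chosen to secure this.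

**Step 5**
Reactants: 7 Diels–Alder adduct aldehyde
Product: 8 dimethyl acetal of 7 (CHO replaced by CH(OMe)2; three configurations unchanged)
Conditions: HC(OMe)3 (5 equiv), CeCl3·7H2O (10 mol %), MeOH, 0 °C → rt, short contact
Reagents that add atoms: trimethyl orthoformate, COC(OC)OC; methanol, CO
Why: Lanthanide-salt-catalysed acetalisation with orthoformate as water scavenger runs close to neutrality, so the TIPS enol ether, the TBS ether and the α-stereocentre C3 should survive.

**Step 6**
Reactants: 8 dimethyl acetal of the adduct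
Product: 10 triisopropylsilyl (3R,4S,5S)-3-[2-(tert-butyldimethylsilyloxy)ethyl]-4-(dimethoxymethyl)-5-methyl-6-oxohexanoate, via methoxy hydroperoxide 9 (not isolated)
Conditions: O3/O2, CH2Cl2/MeOH 5:1, −78 °C, Sudan red 7B end point; Me2S, −78 °C → rt
Reagents that add atoms: ozone, [O-][O+]=O
Why: Ozonolysis (Criegee mechanism): the electron-rich silyl enol ether is the only alkene and reacts far faster than the acetal C–H bond, and the primary ozonide splits into the C7 silyl ester and a C6 carbonyl oxide that methanol traps as 9 and dimethyl sulfide reduces without base, so C2 should keep its configuration.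

**Step 7**
Reactants: 10 aldehyde TIPS ester
Product: 12 methyl (3R,4S,5S)-3-[2-(tert-butyldimethylsilyloxy)ethyl]-4-(dimethoxymethyl)-5-methyl-6-oxohexanoate, via carboxylic acid 11 (not isolated)
Conditions: Et3N·3HF (1.0 equiv), THF, 0 °C; pH 4 wash; TMSCHN2, PhMe/MeOH 4:1, 0 °C
Reagents that add atoms: (trimethylsilyl)diazomethane, C[Si](C)(C)C=[N+]=[N-]
Why: Fluoride cleavage of a silyl ester, whose carboxylate leaving group makes it much more labile than the alkyl TBS ether, followed by diazoalkane O-methylation; both operations are non-basic, so C2 next to the aldehyde should not epimerise.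

**Step 8**
Reactants: 12 aldehyde methyl ester
Product: 13 methyl (3R,4S,5S)-3-[2-(tert-butyldimethylsilyloxy)ethyl]-4-(dimethoxymethyl)-5-(formyloxy)hexanoate
Conditions: mCPBA (purified, 1.5 equiv), CH2Cl2, 0 °C → rt
Reagents that add atoms: 3-chloroperoxybenzoic acid, OOC(=O)c1cccc(Cl)c1
Why: Baeyer–Villiger oxidation of an α-branched aldehyde: in the peracid adduct the secondary carbon C2 migrates in preference to hydrogen and with retention, which installs O1 and turns C6 into a formate carbon, while ester, acetal and silyl ether are inert.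

**Step 9**
Reactants: 13 formate ester
Product: 15 methyl (2S,3S,4S)-4-[2-(tert-butyldimethylsilyloxy)ethyl]-3-(dimethoxymethyl)-2-methyl-3,4-dihydro-2H-pyran-5-carboxylate, via lactol 14 (not isolated)
Conditions: 13 added slowly to LiN(SiMe3)2 (1.2 equiv), THF, −78 → −20 °C; AcOH quench; crude in CH2Cl2, camphor-10-sulfonic acid (CSA, 5 mol %), 4 Å MS, rt
Reagents that add atoms: none
Why: Dieckmann-type intramolecular crossed Claisen condensation followed by acid-catalysed vinylogous esterification: C5 is the only enolisable position, the non-enolisable formate is the most electrophilic acyl group and is reached through a six-membered 6-exo-trig transition state, the β-oxo ester enolate is the thermodynamic sink, and dehydration of 14 leaves the C2–O1 bond and all three stereocentres untouched.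

**Step 10**
Reactants: 15 dihydropyran TBS ether
Product: 16 methyl (2S,3S,4S)-3-(dimethoxymethyl)-4-(2-hydroxyethyl)-2-methyl-3,4-dihydro-2H-pyran-5-carboxylate
Conditions: Et3N·3HF (5 equiv), MeCN, rt
Reagents that add atoms: none
Why: Fluoride desilylation in a slightly acidic, anhydrous medium spares the acetal and avoids a free alkoxide that could lactonise onto the C5 ester.

**Step 11**
Reactants: 16 primary alcohol
Product: 17 2-[(2S,3S,4S)-3-(dimethoxymethyl)-5-(methoxycarbonyl)-2-methyl-3,4-dihydro-2H-pyran-4-yl]acetic acid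
Conditions: 2,2,6,6-tetramethylpiperidine-1-oxyl (TEMPO, 10 mol %), NaClO2 (2 equiv), NaOCl (2 mol %), MeCN/sodium phosphate buffer pH 6.7, 35 °C
Reagents that add atoms: sodium chlorite, [Na+].[O-]Cl=O
Why: Oxoammonium oxidation to the aldehyde coupled with Pinnick-type chlorite oxidation to the acid works at near-neutral pH with only traces of hypochlorite, so the acetal and the push–pull alkene should be preserved.

**Step 12**
Reactants: 18 hydroxytyrosol (4-(2-hydroxyethyl)benzene-1,2-diol)
Product: 19 tris-TBS ether of hydroxytyrosol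
Conditions: TBSCl (3.5 equiv), imidazole, DMF, rt
Reagents that add atoms: tert-butyldimethylsilyl chloride, CC(C)(C)[Si](C)(C)Cl
Why: Exhaustive imidazole-promoted silylation protects the oxidation-prone catechol and needs no selectivity.

**Step 13**
Reactants: 19 tris-TBS ether of hydroxytyrosol
Product: 20 2-[3,4-bis(tert-butyldimethylsilyloxy)phenyl]ethanol
Conditions: camphor-10-sulfonic acid (10 mol %), MeOH/CH2Cl2 1:1, 0 °C
Reagents that add atoms: none
Why: Acid-catalysed methanolysis of silyl ethers is much faster for the basic primary alkyl ether oxygen than for the aryl ether oxygens, so only the alcohol is released.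

**Step 14**
Reactants: 17 pyranylacetic acid; 20 2-[3,4-bis(tert-butyldimethylsilyloxy)phenyl]ethanol
Product: 21 2-[3,4-bis(tert-butyldimethylsilyloxy)phenyl]ethyl ester of 17
Conditions: N,N'-diisopropylcarbodiimide, 4-(dimethylamino)pyridine (DMAP, 10 mol %), CH2Cl2, 0 °C → rt
Reagents that add atoms: none
Why: Steglich esterification of an unhindered CH2CO2H group with a primary alcohol proceeds under mild conditions that leave the acetal, the enol ether ester and the silyl ethers alone.

**Step 15**
Reactants: 21 fully protected ester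
Product: 23 methyl (2S,3S,4S)-4-{2-[2-(3,4-dihydroxyphenyl)ethoxy]-2-oxoethyl}-3-formyl-2-methyl-3,4-dihydro-2H-pyran-5-carboxylate (target), via catechol acetal 22 (not isolated)
Conditions: Et3N·3HF, MeCN, rt, Ar; then 1 M aq. HCl added, rt
Reagents that add atoms: water, O
Why: Non-basic fluoride cleavage of the aryl silyl ethers followed by specific-acid-catalysed acetal hydrolysis; the vinylogous carbonate, both esters and the catechol tolerate dilute acid, and the absence of base avoids enolisation at C3 and retro-oxa-Michael opening at C2.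

**Compound list**

| No. | Name | SMILES | Role |
|---|---|---|---|
| 1 | (E)-pent-3-en-2-one | C/C=C/C(C)=O | starting material |
| 2 | (E)-2-(triisopropylsilyloxy)penta-1,3-diene | C=C(O[Si](C(C)C)(C(C)C)C(C)C)/C=C/C | intermediate |
| 3 | but-3-en-1-ol | C=CCCO | starting material |
| 4 | (but-3-en-1-yloxy)(tert-butyl)dimethylsilane | C=CCCO[Si](C)(C)C(C)(C)C | intermediate |
| 5 | (E)-but-2-enal | C/C=C/C=O | starting material |
| 6 | (E)-5-(tert-butyldimethylsilyloxy)pent-2-enal | O=C/C=C/CCO[Si](C)(C)C(C)(C)C | intermediate |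
| 7 | (1S,2R,6R)-6-[2-(tert-butyldimethylsilyloxy)ethyl]-2-methyl-4-(triisopropylsilyloxy)cyclohex-3-ene-1-carbaldehyde | C[C@@H]1C=C(O[Si](C(C)C)(C(C)C)C(C)C)C[C@@H](CCO[Si](C)(C)C(C)(C)C)[C@@H]1C=O | intermediate |
| 8 | dimethyl acetal of 7 | C[C@@H]1C=C(O[Si](C(C)C)(C(C)C)C(C)C)C[C@@H](CCO[Si](C)(C)C(C)(C)C)[C@@H]1C(OC)OC | intermediate |
| 9 | triisopropylsilyl (3R,4S,5S)-3-[2-(tert-butyldimethylsilyloxy)ethyl]-4-(dimethoxymethyl)-6-hydroperoxy-6-methoxy-5-methylhexanoate (C6 undefined) | COC(OO)[C@@H](C)[C@@H](C(OC)OC)[C@@H](CC(=O)O[Si](C(C)C)(C(C)C)C(C)C)CCO[Si](C)(C)C(C)(C)C | intermediate |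
| 10 | triisopropylsilyl (3R,4S,5S)-3-[2-(tert-butyldimethylsilyloxy)ethyl]-4-(dimethoxymethyl)-5-methyl-6-oxohexanoate | O=C[C@@H](C)[C@@H](C(OC)OC)[C@@H](CC(=O)O[Si](C(C)C)(C(C)C)C(C)C)CCO[Si](C)(C)C(C)(C)C | intermediate |
| 11 | (3R,4S,5S)-3-[2-(tert-butyldimethylsilyloxy)ethyl]-4-(dimethoxymethyl)-5-methyl-6-oxohexanoic acid | O=C[C@@H](C)[C@@H](C(OC)OC)[C@@H](CC(=O)O)CCO[Si](C)(C)C(C)(C)C | intermediate |
| 12 | methyl (3R,4S,5S)-3-[2-(tert-butyldimethylsilyloxy)ethyl]-4-(dimethoxymethyl)-5-methyl-6-oxohexanoate | O=C[C@@H](C)[C@@H](C(OC)OC)[C@@H](CC(=O)OC)CCO[Si](C)(C)C(C)(C)C | intermediate |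
| 13 | methyl (3R,4S,5S)-3-[2-(tert-butyldimethylsilyloxy)ethyl]-4-(dimethoxymethyl)-5-(formyloxy)hexanoate | O=CO[C@@H](C)[C@@H](C(OC)OC)[C@@H](CC(=O)OC)CCO[Si](C)(C)C(C)(C)C | intermediate |
| 14 | C6 lactol, methyl (2S,3S,4S)-4-[2-(tert-butyldimethylsilyloxy)ethyl]-3-(dimethoxymethyl)-6-hydroxy-2-methyltetrahydropyran-5-carboxylate (target numbering; C5, C6 undefined; in equilibrium with the open hydroxymethylene ester) | COC(=O)C1C(O)O[C@@H](C)[C@@H](C(OC)OC)[C@@H]1CCO[Si](C)(C)C(C)(C)C | intermediate |
| 15 | methyl (2S,3S,4S)-4-[2-(tert-butyldimethylsilyloxy)ethyl]-3-(dimethoxymethyl)-2-methyl-3,4-dihydro-2H-pyran-5-carboxylate | COC(=O)C1=CO[C@@H](C)[C@@H](C(OC)OC)[C@@H]1CCO[Si](C)(C)C(C)(C)C | intermediate |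
| 16 | methyl (2S,3S,4S)-3-(dimethoxymethyl)-4-(2-hydroxyethyl)-2-methyl-3,4-dihydro-2H-pyran-5-carboxylate | COC(=O)C1=CO[C@@H](C)[C@@H](C(OC)OC)[C@@H]1CCO | intermediate |
| 17 | 2-[(2S,3S,4S)-3-(dimethoxymethyl)-5-(methoxycarbonyl)-2-methyl-3,4-dihydro-2H-pyran-4-yl]acetic acid | COC(=O)C1=CO[C@@H](C)[C@@H](C(OC)OC)[C@@H]1CC(=O)O | intermediate |
| 18 | hydroxytyrosol | OCCc1ccc(O)c(O)c1 | starting material |
| 19 | tris-TBS ether of hydroxytyrosol | CC(C)(C)[Si](C)(C)OCCc1ccc(O[Si](C)(C)C(C)(C)C)c(O[Si](C)(C)C(C)(C)C)c1 | intermediate |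
| 20 | 2-[3,4-bis(tert-butyldimethylsilyloxy)phenyl]ethanol | OCCc1ccc(O[Si](C)(C)C(C)(C)C)c(O[Si](C)(C)C(C)(C)C)c1 | intermediate |
| 21 | 2-[3,4-bis(tert-butyldimethylsilyloxy)phenyl]ethyl ester of 17 | COC(=O)C1=CO[C@@H](C)[C@@H](C(OC)OC)[C@@H]1CC(=O)OCCc1ccc(O[Si](C)(C)C(C)(C)C)c(O[Si](C)(C)C(C)(C)C)c1 | intermediate |
| 22 | 2-(3,4-dihydroxyphenyl)ethyl ester of 17 (dimethyl acetal of the target) | COC(=O)C1=CO[C@@H](C)[C@@H](C(OC)OC)[C@@H]1CC(=O)OCCc1ccc(O)c(O)c1 | intermediate |
| 23 | methyl (2S,3S,4S)-4-{2-[2-(3,4-dihydroxyphenyl)ethoxy]-2-oxoethyl}-3-formyl-2-methyl-3,4-dihydro-2H-pyran-5-carboxylate | COC(=O)C1=CO[C@@H](C)[C@@H](C=O)[C@@H]1CC(=O)OCCc1ccc(O)c(O)c1 | target |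

**Total step count:** 15.
**Longest linear sequence:** 12 (steps 2–11, 14 and 15, from 3).

**Steps most likely to fail**

**Step 4.**
- What may go wrong: the β-alkyl enal may react sluggishly. The strong acid may protodesilylate the diene. The diene CH2 terminus may add to the activated formyl carbon in a Mukaiyama aldol sense. Facial or endo control may be incomplete.
- Fallback: covalent auxiliary control, setting out from 4 and 2 and coming back at 7.
- Cross-metathesis of 4 with commercial (R)-3-acryloyl-4-benzyloxazolidin-2-one, using the same ruthenium catalyst, would give the (E)-enoyl imide F1.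
- An Et2AlCl-promoted Diels–Alder reaction of F1 with 2 (CH2Cl2, −78 → −30 °C) would follow. The chelated s-cis imide is shielded on its Cα Si face by the benzyl group, so this would give the endo adduct imide F2.
- LiBH4 (Et2O, 1 equiv MeOH) would release the auxiliary and give the primary alcohol F3.
- Parikh–Doering oxidation (SO3·pyridine, DMSO, Et3N) would then give 7.

**Step 9.**
- What may go wrong: the base may attack or decarbonylate the formate, stripping the formyl group before C5 is acylated. The freed alkoxide may then lactonise onto the methyl ester. During the acid stage the acetal may exchange with the enol oxygen.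
- Fallback: lactone-based ring switch, setting out from 13 and coming back at 15.
- K2CO3 in MeOH would remove the formyl group and let the alkoxide close onto C7 to give the δ-lactone F4.
- iBu2AlH (CH2Cl2, −78 °C) would give the lactol F5.
- MsCl/Et3N would dehydrate it to the C5-unsubstituted dihydropyran F6.
- Cl3CCOCl/pyridine would acylate the enol ether at its nucleophilic β-carbon to give the trichloromethyl ketone F7.
- Haloform-type methanolysis (MeOH, Et3N) would deliver 15.
- In this variant the pyran C6 is the former silyloxy-bearing alkene carbon, and the ester carbon comes from trichloroacetyl chloride.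

**Step 8.**
- What may go wrong: hydrogen may migrate in the peracid adduct, oxidising the aldehyde to the acid instead of inserting oxygen. C2 may also epimerise slowly before it is oxidised.
- Fallback: ketone Baeyer–Villiger, setting out from 12 and coming back at 15.
- MeTi(OiPr)3 would add chemoselectively to the aldehyde to give the secondary carbinol F8.
- Dess–Martin periodinane would give the methyl ketone F9.
- Baeyer–Villiger oxidation (mCPBA, or CF3CO3H with Na2HPO4) has only C2 or methyl available to migrate, so it would give the acetate F10 with retention.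
- K2CO3 in MeOH would convert F10 into the δ-lactone F4, which then follows the sequence given for step 9 to 15.

**Further compounds**
F1 | step 4 | (R)-4-benzyl-3-[(E)-5-(tert-butyldimethylsilyloxy)pent-2-enoyl]oxazolidin-2-one | O=C(/C=C/CCO[Si](C)(C)C(C)(C)C)N1C(=O)OC[C@H]1Cc1ccccc1
F2 | step 4 | N-acyl oxazolidinone analogue of 7 (CHO replaced by the (R)-4-benzyl-2-oxooxazolidine-3-carbonyl group) | C[C@@H]1C=C(O[Si](C(C)C)(C(C)C)C(C)C)C[C@@H](CCO[Si](C)(C)C(C)(C)C)[C@@H]1C(=O)N2C(=O)OC[C@H]2Cc3ccccc3
F3 | step 4 | primary alcohol corresponding to 7 (CHO replaced by CH2OH) | C[C@@H]1C=C(O[Si](C(C)C)(C(C)C)C(C)C)C[C@@H](CCO[Si](C)(C)C(C)(C)C)[C@@H]1CO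
F4 | step 9 | (4R,5S,6S)-4-[2-(tert-butyldimethylsilyloxy)ethyl]-5-(dimethoxymethyl)-6-methyltetrahydro-2H-pyran-2-one | O=C1O[C@@H](C)[C@@H](C(OC)OC)[C@@H](C1)CCO[Si](C)(C)C(C)(C)C
F5 | step 9 | lactol of F4 (anomeric centre undefined) | OC1O[C@@H](C)[C@@H](C(OC)OC)[C@@H](C1)CCO[Si](C)(C)C(C)(C)C
F6 | step 9 | C5-unsubstituted analogue of 15 (3,4-dihydro-2H-pyran, same three configurations in space) | C1=CO[C@@H](C)[C@@H](C(OC)OC)[C@@H]1CCO[Si](C)(C)C(C)(C)C
F7 | step 9 | 5-(trichloroacetyl) analogue of 15 | O=C(C(Cl)(Cl)Cl)C1=CO[C@@H](C)[C@@H](C(OC)OC)[C@@H]1CCO[Si](C)(C)C(C)(C)C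
F8 | step 8 | methyl (3R,4S,5S)-3-[2-(tert-butyldimethylsilyloxy)ethyl]-4-(dimethoxymethyl)-6-hydroxy-5-methylheptanoate (C6 undefined) | CC(O)[C@@H](C)[C@@H](C(OC)OC)[C@@H](CC(=O)OC)CCO[Si](C)(C)C(C)(C)C
F9 | step 8 | methyl (3R,4S,5S)-3-[2-(tert-butyldimethylsilyloxy)ethyl]-4-(dimethoxymethyl)-5-methyl-6-oxoheptanoate | CC(=O)[C@@H](C)[C@@H](C(OC)OC)[C@@H](CC(=O)OC)CCO[Si](C)(C)C(C)(C)C
F10 | step 8 | methyl (3R,4S,5S)-5-acetoxy-3-[2-(tert-butyldimethylsilyloxy)ethyl]-4-(dimethoxymethyl)hexanoate | CC(=O)O[C@@H](C)[C@@H](C(OC)OC)[C@@H](CC(=O)OC)CCO[Si](C)(C)C(C)(C)C
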